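C1 is the ring carbon bearing the hydroxyl and the undecanoyl group (ketone carbon C1'), C2 and C5 bear the acetates, and C3=C4 is the ring alkene.
Retrosynthetic cuts, in order: acetyl–O at C5, H–C5 (back to a C5 ketone), the C3=C4 π bond, C2–OAc (back to a C1–C2 oxirane), both oxirane C–O bonds (back to a C1=C2 alkene), the C1' oxidation level, and last C1–C1'.
Enabling feature: on the five-membered ring the C1 hydroxyl is trans to the C2 acetoxy group, and C1 lies between C1' and C5, both carbonyl carbons at the ketone stage. This pattern marks an oxirane across C1 and C2, and the C1=C2 alkene beneath it is an acceptor activated from two sides.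
Forward: the carbocycle is bought and the C11 chain is joined first. The oxirane is the only ring built and is opened one step later, after which C3=C4 and the C5 carbinol are installed.
Stereochemistry: cis fusion of the oxirane ties C1 to C2, and backside attack of acetate places the C2 ester trans to the hydroxyl and cis to the acyl group. Hydride attack on the hydroxyl face of C5 sets the last oxygen cis to the acyl group.

Key step: step 3

Remark: the target has a mirror plane through C1 and the midpoint of C3=C4 (meso). All chiral intermediates are therefore racemic, one enantiomer is drawn with rel-descriptors, and the SMILES of 12 can be written from either enantiomeric series.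

Step 1
Reactants: 1 cyclopent-2-en-1-one; 2 undecanal
Product: 3 2-(1-hydroxyundecyl)cyclopent-2-en-1-one (racemic)
Conditions: Bu3P (0.2 equiv), PhOH (0.2 equiv), THF, rt
Reagents that add atoms: none
Why: Morita–Baylis–Hillman reaction: the phosphine adds reversibly to the β-carbon of 1, the phosphonium enolate adds to aldehyde 2 and phenol-assisted proton transfer releases the catalyst, forging C1–C1' at the α-carbon, a combination well established for cyclopentenone and unbranched aliphatic aldehydes; the carbinol centre forms racemic and disappears in step 2.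

Step 2
Reactants: 3 2-(1-hydroxyundecyl)cyclopent-2-en-1-one
Product: 4 2-undecanoylcyclopent-2-en-1-one
Conditions: Dess–Martin periodinane (1.2 equiv), CH2Cl2, 0 °C to rt; dilution with pentane, filtration through a short silica pad, used at once
Reagents that add atoms: none
Why: Dess–Martin oxidation: the neutral, non-aqueous oxidant takes the allylic alcohol to the ketone without touching the enone, and because the resulting alkylidene β-diketone is a strong acceptor that dimerises on standing it is only filtered and carried straight into step 3.

Step 3
Reactants: 4 2-undecanoylcyclopent-2-en-1-one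
Product: 6 rel-(1R,5S)-1-undecanoyl-6-oxabicyclo[3.1.0]hexan-2-one, via tert-butylperoxy diketone enolate 5 (not isolated)
Conditions: t-BuOOH (5.5 M in decane, 1.2 equiv), DBU (0.3 equiv), CH2Cl2, −20 to 0 °C
Reagents that add atoms: tert-butyl hydroperoxide, CC(C)(C)OO
Why: DBU turns t-BuOOH into its anion, which attacks the electron-poor alkene of 4 at the ring CH (C2); the charge is taken up by C1 and both flanking carbonyl groups (enolate 5), and C1 then bonds to the inner peroxide oxygen while the O–O bond breaks and tert-butoxide leaves to deprotonate the next hydroperoxide. This is a Weitz–Scheffer nucleophilic epoxidation, and the closest known cases are the alkyl hydroperoxide/amidine epoxidations of 2-substituted cycloalkenones and of alkylidene 1,3-dicarbonyl compounds. The oxirane closes in the 3-exo-tet mode, so C2–O forms first and C1–O second. A three-membered ring on a cyclopentane must be cis-fused, so the relative configuration of the new stereocentres C1 and C2 follows from geometry alone, and an achiral precursor on the way to a meso target needs neither facial nor absolute control. The selectivity that matters is conjugate addition at C2 over attack at a carbonyl carbon with retro-Claisen or Baeyer–Villiger cleavage, and it is secured by the double activation of the C1=C2 bond, the low temperature and an anhydrous, hydroxide-free medium with a bulky hydroperoxide and a non-nucleophilic base. Rapid consumption of 4 should also outrun its dimerisation.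

Step 4
Reactants: 6 rel-(1R,5S)-1-undecanoyl-6-oxabicyclo[3.1.0]hexan-2-one
Product: 7 rel-(1R,2R)-2-hydroxy-3-oxo-2-undecanoylcyclopentyl acetate (hydroxyl trans to acetate; acyl cis to acetate)
Conditions: CsOAc (3 equiv), AcOH, 60 °C
Reagents that add atoms: acetic acid, CC(=O)O (delivered as its caesium salt, CC(=O)[O-].[Cs+])
Why: Invertive (SN2) opening of an epoxide by a carboxylate: C1 is fully substituted and its two carbonyl neighbours disfavour cationic character there, so acetate attacks the secondary C2 from the face opposite the oxygen bridge, the stabilised tertiary alkoxide is protonated at once by the solvent (which holds back α-ketol and acyl shifts), and the C2 ester ends trans to the C1 hydroxyl.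

Step 5
Reactants: 7 rel-(1R,2R)-2-hydroxy-3-oxo-2-undecanoylcyclopentyl acetate
Product: 8 rel-(1R,2S)-2-undecanoyl-2,3-bis(trimethylsilyloxy)cyclopent-3-en-1-yl acetate
Conditions: TMSOTf (2.2 equiv), Et3N (4 equiv), CH2Cl2, −78 to −20 °C; used crude
Reagents that add atoms: trimethylsilyl trifluoromethanesulfonate, C[Si](C)(C)OS(=O)(=O)C(F)(F)F
Why: Soft enolisation with a silyl triflate and a tertiary amine: the reagent first caps the C1 hydroxyl (blocking α-ketol rearrangement and crowding the side-chain carbonyl further) and should then enolise the ring ketone toward C4, because cyclopentanone α-hydrogens, held nearly parallel to the carbonyl π system, are removed by amine bases markedly faster than those of an open-chain dialkyl ketone, and the limiting amount of triflate at low temperature exploits this difference; no stereocentre is touched.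

Step 6
Reactants: 8 rel-(1R,2S)-2-undecanoyl-2,3-bis(trimethylsilyloxy)cyclopent-3-en-1-yl acetate
Product: 10 rel-(1R,5R)-5-hydroxy-4-oxo-5-undecanoylcyclopent-2-en-1-yl acetate, via O-silylated enone 9 (not isolated)
Conditions: Pd(OAc)2 (1.1 equiv), MeCN, rt; then 1 M HCl, THF, 0 °C
Reagents that add atoms: none
Why: Saegusa–Ito oxidation: the divalent palladium salt replaces silicon on the enol ether, β-hydride elimination of a C3 hydrogen installs C3=C4, the phosphine-free medium lets the zerovalent palladium released aggregate instead of ionising the new allylic acetate, and brief dilute acid cleaves the labile tertiary trimethylsilyl ether without harming the ester.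

Step 7
Reactants: 10 rel-(1R,5R)-5-hydroxy-4-oxo-5-undecanoylcyclopent-2-en-1-yl acetate
Product: 11 rel-(1R,4S,5R)-4,5-dihydroxy-5-undecanoylcyclopent-2-en-1-yl acetate (new hydroxyl cis to acyl and acetate; trans to the tertiary hydroxyl)
Conditions: CeCl3·7H2O (1.2 equiv), NaBH4 (1.0 equiv), MeOH, −78 °C
Reagents that add atoms: none
Why: Luche reduction: the cerium-modified borohydride adds hydride 1,2 to the conjugated ring ketone much faster than to the saturated side-chain ketone buried next to the fully substituted C1, and since the acyl chain on C1 and the acetate on C2 screen one face of the flat cyclopentenone, hydride should enter from the face of the small C1 hydroxyl and push the new C5 hydroxyl cis to the acyl group.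

Step 8
Reactants: 11 rel-(1R,4S,5R)-4,5-dihydroxy-5-undecanoylcyclopent-2-en-1-yl acetate
Product: 12 (1R,4S,5r)-5-hydroxy-5-undecanoylcyclopent-2-ene-1,4-diyl diacetate (meso; target)
Conditions: Ac2O (1.5 equiv), pyridine, CH2Cl2, 0 °C to rt
Reagents that add atoms: acetic anhydride, CC(=O)OC(C)=O
Why: Acetylation with acetic anhydride in pyridine: without an acyl-transfer catalyst only the secondary allylic C5 hydroxyl should react, the tertiary C1 hydroxyl being hindered and deactivated by the adjacent ketone, and esterification makes C2 and C5 equivalent so that the racemic monoacetate converges on the single meso diacetate.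

Compound list
1 | cyclopent-2-en-1-one | O=C1C=CCC1 | starting material
2 | undecanal | CCCCCCCCCCC=O | starting material
3 | 2-(1-hydroxyundecyl)cyclopent-2-en-1-one (racemic, one enantiomer drawn) | CCCCCCCCCC[C@H](O)C1=CCCC1=O | intermediate
4 | 2-undecanoylcyclopent-2-en-1-one | CCCCCCCCCCC(=O)C1=CCCC1=O | intermediate
5 | enolate of 3-(tert-butylperoxy)-2-undecanoylcyclopentan-1-one (protonated DBU as counter-ion, not isolated) | CCCCCCCCCCC(=O)C1=C([O-])CC[C@@H]1OOC(C)(C)C | intermediate
6 | rel-(1R,5S)-1-undecanoyl-6-oxabicyclo[3.1.0]hexan-2-one (cis-fused, racemic) | CCCCCCCCCCC(=O)[C@]12O[C@H]1CCC2=O | intermediate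
7 | rel-(1R,2R)-2-hydroxy-3-oxo-2-undecanoylcyclopentyl acetate | CCCCCCCCCCC(=O)[C@]1(O)[C@H](OC(C)=O)CCC1=O | intermediate
8 | rel-(1R,2S)-2-undecanoyl-2,3-bis(trimethylsilyloxy)cyclopent-3-en-1-yl acetate | CCCCCCCCCCC(=O)[C@]1(O[Si](C)(C)C)[C@H](OC(C)=O)CC=C1O[Si](C)(C)C | intermediate
9 | rel-(1R,5R)-4-oxo-5-undecanoyl-5-(trimethylsilyloxy)cyclopent-2-en-1-yl acetate (not isolated) | CCCCCCCCCCC(=O)[C@]1(O[Si](C)(C)C)[C@H](OC(C)=O)C=CC1=O | intermediate
10 | rel-(1R,5R)-5-hydroxy-4-oxo-5-undecanoylcyclopent-2-en-1-yl acetate | CCCCCCCCCCC(=O)[C@]1(O)[C@H](OC(C)=O)C=CC1=O | intermediate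
11 | rel-(1R,4S,5R)-4,5-dihydroxy-5-undecanoylcyclopent-2-en-1-yl acetate | CCCCCCCCCCC(=O)[C@]1(O)[C@H](OC(C)=O)C=C[C@@H]1O | intermediate
12 | (1R,4S,5r)-5-hydroxy-5-undecanoylcyclopent-2-ene-1,4-diyl diacetate (meso) | CCCCCCCCCCC(=O)[C@@]1(O)[C@@H](OC(C)=O)C=C[C@H]1OC(C)=O | target

Total step count: 8. Longest linear sequence: 8.

Steps most likely to fail

(a) Risk at step 5: the silyl triflate/amine pair may enolise the side-chain ketone toward C2' alongside the ring ketone, so that the palladium oxidation that follows also desaturates the chain.
- The fallback sets out from 3 and returns at 10. C1' is held at the alcohol level until the ring alkene is in place, which leaves C5 as the only ketone that can be enolised.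
- TBSCl and imidazole in DMF should convert 3 into 2-[1-(tert-butyldimethylsilyloxy)undecyl]cyclopent-2-en-1-one F1.
- The same t-BuOOH/DBU epoxidation, now at rt on a singly activated enone, makes the same C1–O and C2–O bonds. It gives 1-[1-(tert-butyldimethylsilyloxy)undecyl]-6-oxabicyclo[3.1.0]hexan-2-one F2 as C1' epimers that converge later.
- CsOAc in AcOH opens it to 2-[1-(tert-butyldimethylsilyloxy)undecyl]-2-hydroxy-3-oxocyclopentyl acetate F3.
- TMSOTf/Et3N gives 2-[1-(tert-butyldimethylsilyloxy)undecyl]-2,3-bis(trimethylsilyloxy)cyclopent-3-en-1-yl acetate F4.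
- Pd(OAc)2 in MeCN gives 5-[1-(tert-butyldimethylsilyloxy)undecyl]-4-oxo-5-(trimethylsilyloxy)cyclopent-2-en-1-yl acetate F5.
- Aqueous HF in MeCN strips both silyl ethers to 5-hydroxy-5-(1-hydroxyundecyl)-4-oxocyclopent-2-en-1-yl acetate F6.
- Dess–Martin oxidation of the secondary C1' alcohol then delivers 10.

(b) Risk at step 7: an electronic preference for attack anti to the C1–O bond may compete with the steric bias, so that hydride delivery to C5 loses its facial selectivity.
- The fallback sets out from 10 and returns at 12. The C5 configuration is then fixed by substitution instead of by hydride approach.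
- The epimeric alcohols from the reduction are separated, and 11 goes on as planned.
- The epimer rel-(1R,4R,5R)-4,5-dihydroxy-5-undecanoylcyclopent-2-en-1-yl acetate F7 is submitted to Mitsunobu inversion with acetic acid (PPh3, DIAD, THF, 0 °C).
- This displaces the activated C5 oxygen from the rear and gives 12 directly. The C1 hydroxyl is syn to the leaving group and cannot close an epoxide.

(c) Risk at step 4: substitution by the weakly nucleophilic, hydrogen-bonded acetate may be so slow that thermal acyl migration or loss of the acyl group by retro-Claisen cleavage overtakes it.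
- The fallback sets out from 6 and returns at 7. The oxygen is introduced with the smaller nucleophile water, and the ester is added afterwards.
- Catalytic HClO4 in THF–water at 0 °C to rt should open the protonated oxirane at C2 with inversion to rel-(2R,3R)-2,3-dihydroxy-2-undecanoylcyclopentan-1-one F8.
- Ac2O in pyridine at 0 °C then acetylates only the secondary hydroxyl to give 7.

Further compounds
F1 | step 5 | 2-[1-(tert-butyldimethylsilyloxy)undecyl]cyclopent-2-en-1-one (racemic) | CCCCCCCCCC[C@H](O[Si](C)(C)C(C)(C)C)C1=CCCC1=O
F2 | step 5 | 1-[1-(tert-butyldimethylsilyloxy)undecyl]-6-oxabicyclo[3.1.0]hexan-2-one (ring as in 6, both C1' epimers) | CCCCCCCCCCC(O[Si](C)(C)C(C)(C)C)[C@]12O[C@H]1CCC2=O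
F3 | step 5 | 2-[1-(tert-butyldimethylsilyloxy)undecyl]-2-hydroxy-3-oxocyclopentyl acetate (ring as in 7, both C1' epimers) | CCCCCCCCCCC(O[Si](C)(C)C(C)(C)C)[C@]1(O)[C@H](OC(C)=O)CCC1=O
F4 | step 5 | 2-[1-(tert-butyldimethylsilyloxy)undecyl]-2,3-bis(trimethylsilyloxy)cyclopent-3-en-1-yl acetate (both C1' epimers) | CCCCCCCCCCC(O[Si](C)(C)C(C)(C)C)[C@]1(O[Si](C)(C)C)[C@H](OC(C)=O)CC=C1O[Si](C)(C)C
F5 | step 5 | 5-[1-(tert-butyldimethylsilyloxy)undecyl]-4-oxo-5-(trimethylsilyloxy)cyclopent-2-en-1-yl acetate (both C1' epimers) | CCCCCCCCCCC(O[Si](C)(C)C(C)(C)C)[C@]1(O[Si](C)(C)C)[C@H](OC(C)=O)C=CC1=O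
F6 | step 5 | 5-hydroxy-5-(1-hydroxyundecyl)-4-oxocyclopent-2-en-1-yl acetate (ring as in 10, both C1' epimers) | CCCCCCCCCCC(O)[C@]1(O)[C@H](OC(C)=O)C=CC1=O
F7 | step 7 | rel-(1R,4R,5R)-4,5-dihydroxy-5-undecanoylcyclopent-2-en-1-yl acetate | CCCCCCCCCCC(=O)[C@]1(O)[C@H](OC(C)=O)C=C[C@H]1O
F8 | step 4 | rel-(2R,3R)-2,3-dihydroxy-2-undecanoylcyclopentan-1-one | CCCCCCCCCCC(=O)[C@]1(O)[C@H](O)CCC1=O
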